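# Proposal: (+)-Lariciresinol 9-O-stearate by an acetal-tethered oxocarbenium–enol ether cyclisation

Atom labels used throughout: oxolane ring A = O1, C2 (aryl), C3 (bears C9H2–O9), C4 (bears the benzylic carbon C7'), C5. Ring B is the temporary second oxolane O9, C9, C3, C4, C7'.

## The problem

The target 24 is the C9 stearate of (+)-lariciresinol. It has one oxolane (ring A) with a guaiacyl group on C2, an acyloxymethyl arm on C3 and a guaiacylmethyl group on C4, in the configuration (2S,3R,4R): the C2 aryl is trans to C9, and C9 is cis to C7'.

The three stereocentres are contiguous and C3 is the hub. The 3,4-cis relation puts both carbon arms on one face, which is not what enolate alkylation or equilibration delivers, so C4 must be set by delivery from the C3 arm or by a face-selective addition.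

C2 is a benzylic ether carbon para to a phenolic oxygen. With a donating para oxygen it ionises under acid (epimerisation, ring opening, Friedel–Crafts closure to an aryltetralin) and its C–O bond is open to hydrogenolysis.

The ester must be placed on the one aliphatic hydroxyl beside two phenols. Once in place it excludes strong base, hydride reagents and hard nucleophiles.

The enabling feature is the chain O9–C9–C3–C4–C7', which lies on one face of ring A. A temporary O9–C7' bond turns the target into a cis-fused 3,7-dioxabicyclo[3.3.0]octane, and ring B can only be cis-fused. Closing ring B from O9 therefore delivers C7' to C4 on the face of C9. Reopening it at the benzylic C7'–O9 bond returns the free C9 hydroxyl and the C7' methylene.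

## Retrosynthesis

**24 ⇒ 22 + 23.** The acyl–O9 bond is cut last. An ester introduced earlier would not survive the hydride and hydroxide steps. (+)-Lariciresinol 22 is a well-characterised checkpoint. The forward step must acylate a primary aliphatic hydroxyl beside two phenols, which a lipase with the enol ester 23 should do without protecting groups.

**22 ⇒ 21.** Both phenols are masked, but differently. The arene on C2 carries a 4-methylbenzenesulfonate and the arene on C7' a triisopropylsilyl ether. One hydroxide treatment should remove both. The reason for the difference lies in the next cut.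

**21 ⇒ 19 (through 20).** The C7'–O9 bond is re-formed and C5 is raised from CH2 to a methyl acetal. Forward, both changes are ionic silane reductions.

- Hydrogenolysis of a symmetric bis-phenol bicycle was the neighbouring option. It is regiochemically safe only if ring closure gives the exo aryl at C7', because only then are the two benzylic C–O bonds equivalent after C5 is deoxygenated.
- That cannot be relied on. The tether fixes the face of C4, not the orientation of the aryl group on C7', and kinetically controlled closures of this kind are known to favour the endo aryl. An exo,endo bicycle has two different benzylic bonds, and cutting the wrong one destroys C2.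
- The two arenes are therefore made electronically different. The sulfonylated para oxygen cannot stabilise a cation at C2; the silylated para oxygen can stabilise one at C7'. Acid plus hydride should then cut only C7'–O9, whatever the configuration at C7'.
- The same sulfonate protects C2 against epimerisation in every acidic step.

**19 ⇒ 14 + 16 (key disconnection).** C4–C7' and O9–C7' are cut, and the C5 methoxy group is returned to the acetal carbon. The molecule falls into two vanillin-derived halves, and three stereocentres of 19 reduce to the two of 14. Forward, acetal exchange at O9 must come first, and the tethered oxocarbenium ion must then be attacked by the enol ether carbon C4. An untethered C–C bond formation would occur anti to the C3 arm and give the wrong 3,4-relation.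

**14 ⇒ 13 ⇒ 11 ⇒ 8.** The C9 alcohol is traced to an acyl oxazolidinone (reduction), the enol ether to a lactol (dehydration), and the lactol to a terminal alkene (ozonolysis). C5 is thus carried through the aldol as an alkene at the aldehyde oxidation level. Carrying C5 at the carboxyl level would need the selective reduction of one carboxyl-derived carbon beside another, hydroperoxide cleavage of the auxiliary in the presence of the aryl sulfonate, and protection of O9 during half-reduction. The alkene route needs none of these and no protecting group on O9.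

**8 ⇒ 6 + 2.** The C2–C3 bond is cut by an auxiliary-controlled syn aldol, which sets both stereocentres of 14 at once. The syn relation becomes 2,3-trans once O1 and C4 are joined in ring A. The aldehyde 2 already carries the sulfonate.

**6 ⇒ 3 + 4; 2, 15 and 16 ⇒ 1.** The imide 6 comes from the oxazolidinone 3 and the acid chloride 4. Both aryl building blocks come from vanillin 1: by sulfonylation (2), and by silylation (15) followed by acetalisation (16).

## Roads not taken

**Alternative 1:** Cut at C2–C3 and C4–C7' on a chiral-pool butenolide.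

- Forward key step: the lithiated dithiane A2 adds to the β-carbon of the (R)-butenolide A1 anti to the trityloxymethyl group. The enolate is then benzylated with A3 anti to the new substituent, giving the trans,trans lactone A4.
- Merits: two C–C bonds and both C3 and C4 are set in one flask by substrate control from a cheap chiral source. The trans relation in the lactone becomes the required 3,4-cis relation once ring A is formed.
- Weak points: in A4 the γ-carbon carries one carbon too many, so C9 must be exposed by detritylation, glycol cleavage and reduction. The dithiane must be unmasked and C2 reduced with no control element other than the preference of the final ring closure. The lactone carbonyl must be taken down to C5H2, and ring A is closed through a benzylic cation at C2 beside an electron-rich arene, where aryltetralin formation competes.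
- Comparison: A4 fixes C3/C4 as reliably as the chosen route, and its three-component union is more convergent. The chosen plan is clearly shorter, sets C2 in the aldol as a defined centre, and never ionises it.

**Alternative 2:** Cut at O1–C5 of a lactone, made by desymmetrising ring expansion of the cyclobutanone A5.

- Forward key step: an enantioselective Baeyer–Villiger oxidation inserts oxygen next to one of the two enantiotopic CH2 groups of A5 and gives the (R)-lactone A6. A trans-selective aldol of A6 with 15, reduction of both carbonyl-derived carbons to alcohols, and acid-mediated closure at C2 would lead to 22 after desilylation.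
- Merits: this is the shortest road, about nine steps to 24. All stereocentres follow from the one set in A6, and there is no auxiliary.
- Weak points: the enantiotopic discrimination relies on a catalyst reading a remote benzyl group, and no later crystalline or diastereomeric stage allows the enantiomeric purity to be raised. The oxidant meets an electron-rich arene. Ring A is closed by ionising C2 under acid, so its configuration is only thermodynamic and the aryltetralin pathway is open.
- Comparison: in step count and protecting-group economy this alternative is better. The chosen plan offers absolute configuration from an auxiliary with separable diastereomers, a C2 centre that is set once and held by the sulfonate, and a 3,4-cis relation enforced by geometry.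

**Alternative 3:** Cut at C3–C4 by radical cyclisation of the epoxy cinnamyl ether A7.

- Forward key step: Cp2TiCl (trivalent titanium) opens the terminal epoxide of A7 homolytically to the C3 radical with titanium on O9. 5-exo closure onto the cinnamyl alkene forms C3–C4 and ring A. The benzylic radical at C7' is reduced by a second equivalent and protonated, giving the bis-silyl ether A8.
- Merits: one step builds ring A, leaves O9 free and C7' as CH2, and needs no tether to remove. The neutral conditions spare the benzylic ether. A8 has both phenols masked, so the stearate could be introduced by ordinary acylation before desilylation. That is a simpler endgame than the enzymatic step chosen here, and the whole route is shorter.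
- Weak points: C3 passes through a planar radical, so C3 and C4 are both set in the cyclisation by conformational preference only (Beckwith–Houk chair-like closure). Diastereomers are to be expected and must be separated. A7 must be made enantioenriched, most plausibly by a kinetic-resolution epoxidation that discards half the material. Its electron-rich benzylic ether is also exposed to a Lewis-acidic titanium reagent used in excess.
- Comparison: Alternative 3 wins on length and endgame. The chosen plan offers the tether-enforced 3,4-cis relation and the auxiliary-based control of C2 and C3 without a resolution.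

Key step: step 9

Remark on the chemistry (assumption): 19 is drawn with the aryl group on C7' endo and the methoxy group on C5 exo, as expected for kinetic closure. Both centres are erased in step 10, so any epimer at C7' or C5 converges on 21. Lactol 11 is used as its anomeric mixture.

## Route

Step 1
Reactants: 1 vanillin
Product: 2 4-formyl-2-methoxyphenyl 4-methylbenzenesulfonate
Conditions: TsCl, Et3N, DMAP (cat.), CH2Cl2, 0 °C → rt
Reagents that add atoms: 4-methylbenzenesulfonyl chloride, Cc1ccc(cc1)S(=O)(=O)Cl
Why: Sulfonylation of the phenol under nucleophilic catalysis; the aldehyde is untouched, and the aryl sulfonate withstands boron enolates, ozone, hydride and Lewis acids while turning the para oxygen into a non-donor.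

Step 2
Reactants: 3 (S)-4-benzyl-1,3-oxazolidin-2-one; 4 pent-4-enoyl chloride
Product: 6 (S)-4-benzyl-3-(pent-4-enoyl)-1,3-oxazolidin-2-one, via lithium oxazolidinide 5 (not isolated)
Conditions: n-BuLi, THF, −78 °C; then 4, −78 → 0 °C
Reagents that add atoms: none
Why: N-Acylation of the lithiated oxazolidinone by an acid chloride; no stereocentre is involved.

Step 3
Reactants: 6 (S)-4-benzyl-3-(pent-4-enoyl)-1,3-oxazolidin-2-one; 2 4-formyl-2-methoxyphenyl 4-methylbenzenesulfonate
Product: 8 (4S)-4-benzyl-3-[(2S)-2-{(S)-hydroxy[3-methoxy-4-(tosyloxy)phenyl]methyl}pent-4-enoyl]-1,3-oxazolidin-2-one, via boron enolate 7 (not isolated)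
Conditions: Bu2BOTf, i-Pr2NEt, CH2Cl2, 0 °C; then 2, −78 → 0 °C; pH 7 buffer, MeOH, H2O2 (30%), 0 °C
Reagents that add atoms: none
Why: Evans syn aldol: the (Z)-boron enolate 7 reacts through a Zimmerman–Traxler chair on the enolate face opposite the benzyl group of the auxiliary, setting the α-carbon (future C3) and the carbinol carbon (future C2) as S,S; this syn relation becomes 2,3-trans once O1 and C4 are joined in ring A.

Step 4
Reactants: 8 (4S)-4-benzyl-3-[(2S)-2-{(S)-hydroxy[3-methoxy-4-(tosyloxy)phenyl]methyl}pent-4-enoyl]-1,3-oxazolidin-2-one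
Product: 11 (4S)-4-benzyl-3-({(2S,3S)-5-hydroxy-2-[3-methoxy-4-(tosyloxy)phenyl]oxolan-3-yl}carbonyl)-1,3-oxazolidin-2-one, via ozonide 9 (not isolated), via hydroxy aldehyde 10 (not isolated)
Conditions: O3, CH2Cl2, −78 °C; Me2S, −78 °C → rt
Reagents that add atoms: ozone, [O-][O+]=O
Why: Ozonolysis with reductive work-up (Criegee mechanism) cleaves the terminal alkene much faster than it attacks the sulfonylated arene, and the γ-hydroxy aldehyde 10 closes spontaneously to the five-membered lactol; C2 and C3 are not touched.

Step 5
Reactants: 11 (4S)-4-benzyl-3-({(2S,3S)-5-hydroxy-2-[3-methoxy-4-(tosyloxy)phenyl]oxolan-3-yl}carbonyl)-1,3-oxazolidin-2-one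
Product: 13 (4S)-4-benzyl-3-({(2S,3S)-2-[3-methoxy-4-(tosyloxy)phenyl]-2,3-dihydrofuran-3-yl}carbonyl)-1,3-oxazolidin-2-one, via anomeric mesylate 12 (not isolated)
Conditions: MsCl, Et3N, CH2Cl2, −40 °C → rt
Reagents that add atoms: none
Why: Lactol dehydration to a 2,3-dihydrofuran: the anomeric mesylate ionises with help from O1 and Et3N removes a proton from C4, the only carbon next to C5; the trans arrangement at C2/C3 is also the thermodynamically preferred one, so any reversible enolisation at C3 should not erode it.

Step 6
Reactants: 13 (4S)-4-benzyl-3-({(2S,3S)-2-[3-methoxy-4-(tosyloxy)phenyl]-2,3-dihydrofuran-3-yl}carbonyl)-1,3-oxazolidin-2-one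
Product: 14 {(2S,3R)-2-[3-methoxy-4-(tosyloxy)phenyl]-2,3-dihydrofuran-3-yl}methanol
Conditions: LiBH4, H2O (1 equiv), Et2O–THF, 0 °C; aq. NaOH work-up
Reagents that add atoms: none
Why: Reductive removal of the oxazolidinone auxiliary: hydride attacks the exocyclic imide carbonyl and the released aldehyde is reduced on to the primary alcohol, while the enol ether and the aryl sulfonate are inert; C3 keeps its geometry (the descriptor changes from S to R by priority only), and a basic work-up protects the enol ether.

Step 7
Reactants: 1 vanillin
Product: 15 3-methoxy-4-(triisopropylsilyloxy)benzaldehyde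
Conditions: TIPSCl, imidazole, DMF, rt
Reagents that add atoms: chlorotriisopropylsilane, CC(C)[Si](Cl)(C(C)C)C(C)C
Why: Silylation of the phenol with imidazole as base and nucleophilic catalyst; the silyl ether keeps the para oxygen a strong donor, which the ionisations in steps 9 and 10 require.

Step 8
Reactants: 15 3-methoxy-4-(triisopropylsilyloxy)benzaldehyde
Product: 16 [4-(dimethoxymethyl)-2-methoxyphenoxy]triisopropylsilane
Conditions: HC(OMe)3, p-TsOH·H2O (cat.), MeOH, rt; K2CO3 quench
Reagents that add atoms: trimethyl orthoformate, COC(OC)OC; methanol (solvent that exchanges into the acetal), CO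
Why: Acid-catalysed acetalisation driven by the orthoformate as water scavenger; the aryl silyl ether tolerates catalytic acid in methanol, and a basic quench prevents reversion.

Step 9
Reactants: 14 {(2S,3R)-2-[3-methoxy-4-(tosyloxy)phenyl]-2,3-dihydrofuran-3-yl}methanol; 16 [4-(dimethoxymethyl)-2-methoxyphenoxy]triisopropylsilane
Product: 19 (1R,3aR,4S,6R,6aS)-6-methoxy-4-[3-methoxy-4-(tosyloxy)phenyl]-1-[3-methoxy-4-(triisopropylsilyloxy)phenyl]tetrahydro-1H,3H-furo[3,4-c]furan, via trimethylsilyl ether 17 (not isolated), via mixed acetal 18 (not isolated)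
Conditions: TMSOTf (1.2 equiv), 2,6-di-tert-butyl-4-methylpyridine (1.1 equiv), CH2Cl2, −78 °C; Et3N, aq. NaHCO3
Reagents that add atoms: none
Why: The hydroxyl is silylated in the flask (17), TMSOTf ionises 16 to the aryl(methoxy)carbenium ion, and O9 captures it with loss of its silyl group to give the mixed acetal 18. A second ionisation removes the remaining methoxy group of 18 and leaves the oxocarbenium ion O9=C7' held on the C9 face of the dihydrofuran; C4 of the enol ether adds to C7', the charge moves to C5 where O1 stabilises it, and the methoxysilane formed earlier returns the methoxy group and regenerates the silyl triflate. The closest known reaction type is the Lewis-acid-promoted acetal–enol ether (Prins/Mukaiyama-type) cyclisation of 2-aryl-3-(hydroxymethyl)-2,3-dihydrofurans with aryl aldehyde dimethyl acetals to 2,6-diaryl-3,7-dioxabicyclo[3.3.0]octane acetals. Ring B (O9, C9, C3, C4, C7') closes 5-exo with respect to the enol ether double bond (endo with respect to C=O+), and a three-atom tether anchored on C3 can reach C4 only on its own face, so the fusion is cis and C3 sets C4 in the configuration required in 24. C7' is expected to form with its aryl group endo (compact synclinal approach of the oxocarbenium ion over the enol ether under kinetic control) and C5 with methoxy on the convex face; neither centre is carried into 24. The step needs O-tethering to precede C–C bond formation, which the fast reversible capture of the cation by oxygen and the intramolecular closure should secure, and the hindered pyridine removes triflic acid so that the enol ether is not protonated. It also needs C2 to stay intact under the Lewis acid, which the sulfonylated arene secures.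

Step 10
Reactants: 19 (1R,3aR,4S,6R,6aS)-6-methoxy-4-[3-methoxy-4-(tosyloxy)phenyl]-1-[3-methoxy-4-(triisopropylsilyloxy)phenyl]tetrahydro-1H,3H-furo[3,4-c]furan
Product: 21 {(2S,3R,4R)-2-[3-methoxy-4-(tosyloxy)phenyl]-4-[3-methoxy-4-(triisopropylsilyloxy)benzyl]oxolan-3-yl}methanol, via furofuran 20 (not isolated)
Conditions: Et3SiH (6 equiv), BF3·OEt2 (3 equiv), CH2Cl2, −78 °C, then 0 °C → rt; aq. NaHCO3
Reagents that add atoms: none
Why: Two Kursanov–Parnes ionic hydrogenations in one flask: at −78 °C the acetal ionises to the O1-stabilised oxocarbenium ion and is reduced to C5H2 (20); on warming, BF3 on O9 ionises the benzylic C7'–O9 bond, whose cation is stabilised by the para silyloxy group, and the silane reduces it to the C7' methylene while O9 is released as the alcohol on work-up. The C2–O1 bond is held because its arene carries the sulfonylated, non-donating oxygen, C4–H is not involved so C4 is retained, and a cation at C7' cannot close onto the C2 arene because the two groups are trans across ring A.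

Step 11
Reactants: 21 {(2S,3R,4R)-2-[3-methoxy-4-(tosyloxy)phenyl]-4-[3-methoxy-4-(triisopropylsilyloxy)benzyl]oxolan-3-yl}methanol
Product: 22 (+)-lariciresinol
Conditions: KOH, MeOH–H2O, 60 °C, Ar; aq. NH4Cl
Reagents that add atoms: none
Why: Hydroxide cleaves the aryl sulfonate at sulfur and the aryl silyl ether at silicon, both with phenoxide as leaving group; the substrate has no ester and no base-labile stereocentre, and oxygen is excluded to protect the phenoxides.

Step 12
Reactants: 22 (+)-lariciresinol; 23 vinyl stearate
Product: 24 [(2S,3R,4R)-2-(4-hydroxy-3-methoxyphenyl)-4-(4-hydroxy-3-methoxybenzyl)oxolan-3-yl]methyl octadecanoate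
Conditions: immobilised Candida antarctica lipase B, 2-methylbutan-2-ol, 4 Å molecular sieves, 50 °C
Reagents that add atoms: none
Why: Lipase-catalysed transesterification with an enol ester, made irreversible by tautomerisation of vinyl alcohol to acetaldehyde; the acyl-enzyme is taken up by the primary aliphatic hydroxyl, whereas phenols are not acylated under these conditions, and no stereocentre is touched.

## Compound list

1 | vanillin | COc1cc(C=O)ccc1O | starting material
2 | 4-formyl-2-methoxyphenyl 4-methylbenzenesulfonate | COc1cc(C=O)ccc1OS(=O)(=O)c1ccc(C)cc1 | intermediate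
3 | (S)-4-benzyl-1,3-oxazolidin-2-one | O=C1N[C@@H](Cc2ccccc2)CO1 | starting material
4 | pent-4-enoyl chloride | C=CCCC(=O)Cl | starting material
5 | lithium salt of 3 (not isolated) | [Li+].O=C1[N-][C@@H](Cc2ccccc2)CO1 | intermediate
6 | (S)-4-benzyl-3-(pent-4-enoyl)-1,3-oxazolidin-2-one | C=CCCC(=O)N1[C@@H](Cc2ccccc2)COC1=O | intermediate
7 | (Z)-dibutylboron enolate of 6 (not isolated) | C=CC/C=C(\OB(CCCC)CCCC)N1[C@@H](Cc2ccccc2)COC1=O | intermediate
8 | (4S)-4-benzyl-3-[(2S)-2-{(S)-hydroxy[3-methoxy-4-(tosyloxy)phenyl]methyl}pent-4-enoyl]-1,3-oxazolidin-2-one | O=C(N1[C@@H](Cc2ccccc2)COC1=O)[C@H]([C@H](O)c1ccc(OS(=O)(=O)c2ccc(C)cc2)c(OC)c1)CC=C | intermediate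
9 | ozonide (1,2,4-trioxolane) of 8 (not isolated) | O=C(N1[C@@H](Cc2ccccc2)COC1=O)[C@H]([C@H](O)c1ccc(OS(=O)(=O)c2ccc(C)cc2)c(OC)c1)CC1OCOO1 | intermediate
10 | (4S)-4-benzyl-3-[(2S)-2-{(S)-hydroxy[3-methoxy-4-(tosyloxy)phenyl]methyl}-4-oxobutanoyl]-1,3-oxazolidin-2-one (not isolated) | O=C(N1[C@@H](Cc2ccccc2)COC1=O)[C@H]([C@H](O)c1ccc(OS(=O)(=O)c2ccc(C)cc2)c(OC)c1)CC=O | intermediate
11 | (4S)-4-benzyl-3-({(2S,3S)-5-hydroxy-2-[3-methoxy-4-(tosyloxy)phenyl]oxolan-3-yl}carbonyl)-1,3-oxazolidin-2-one (anomers at C5) | O=C(N1[C@@H](Cc2ccccc2)COC1=O)[C@H]1CC(O)O[C@@H]1c1ccc(OS(=O)(=O)c2ccc(C)cc2)c(OC)c1 | intermediate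
12 | C5 methanesulfonate of 11 (not isolated) | O=C(N1[C@@H](Cc2ccccc2)COC1=O)[C@H]1CC(OS(C)(=O)=O)O[C@@H]1c1ccc(OS(=O)(=O)c2ccc(C)cc2)c(OC)c1 | intermediate
13 | (4S)-4-benzyl-3-({(2S,3S)-2-[3-methoxy-4-(tosyloxy)phenyl]-2,3-dihydrofuran-3-yl}carbonyl)-1,3-oxazolidin-2-one | O=C(N1[C@@H](Cc2ccccc2)COC1=O)[C@H]1C=CO[C@@H]1c1ccc(OS(=O)(=O)c2ccc(C)cc2)c(OC)c1 | intermediate
14 | {(2S,3R)-2-[3-methoxy-4-(tosyloxy)phenyl]-2,3-dihydrofuran-3-yl}methanol | OC[C@H]1C=CO[C@@H]1c1ccc(OS(=O)(=O)c2ccc(C)cc2)c(OC)c1 | intermediate
15 | 3-methoxy-4-(triisopropylsilyloxy)benzaldehyde | COc1cc(C=O)ccc1O[Si](C(C)C)(C(C)C)C(C)C | intermediate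
16 | [4-(dimethoxymethyl)-2-methoxyphenoxy]triisopropylsilane | COC(OC)c1ccc(O[Si](C(C)C)(C(C)C)C(C)C)c(OC)c1 | intermediate
17 | trimethylsilyl ether of 14 (not isolated) | C[Si](C)(C)OC[C@H]1C=CO[C@@H]1c1ccc(OS(=O)(=O)c2ccc(C)cc2)c(OC)c1 | intermediate
18 | mixed methyl acetal of 14 and 15, O9–C7' tether in place (not isolated; acetal carbon unassigned) | COC(OC[C@H]1C=CO[C@@H]1c2ccc(OS(=O)(=O)c3ccc(C)cc3)c(OC)c2)c4ccc(O[Si](C(C)C)(C(C)C)C(C)C)c(OC)c4 | intermediate
19 | (1R,3aR,4S,6R,6aS)-6-methoxy-4-[3-methoxy-4-(tosyloxy)phenyl]-1-[3-methoxy-4-(triisopropylsilyloxy)phenyl]tetrahydro-1H,3H-furo[3,4-c]furan (cis-fused; C2 aryl exo, C7' aryl endo, C5 methoxy exo) | O2C[C@H]1[C@@H]([C@@H]2c3ccc(O[Si](C(C)C)(C(C)C)C(C)C)c(OC)c3)[C@H](OC)O[C@@H]1c4ccc(OS(=O)(=O)c5ccc(C)cc5)c(OC)c4 | intermediate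
20 | (1R,3aR,4S,6aR)-4-[3-methoxy-4-(tosyloxy)phenyl]-1-[3-methoxy-4-(triisopropylsilyloxy)phenyl]tetrahydro-1H,3H-furo[3,4-c]furan (not isolated) | O2C[C@H]1[C@@H]([C@@H]2c3ccc(O[Si](C(C)C)(C(C)C)C(C)C)c(OC)c3)CO[C@@H]1c4ccc(OS(=O)(=O)c5ccc(C)cc5)c(OC)c4 | intermediate
21 | {(2S,3R,4R)-2-[3-methoxy-4-(tosyloxy)phenyl]-4-[3-methoxy-4-(triisopropylsilyloxy)benzyl]oxolan-3-yl}methanol | OC[C@H]1[C@@H](Cc2ccc(O[Si](C(C)C)(C(C)C)C(C)C)c(OC)c2)CO[C@@H]1c1ccc(OS(=O)(=O)c2ccc(C)cc2)c(OC)c1 | intermediate
22 | (+)-lariciresinol | OC[C@H]1[C@@H](Cc2ccc(O)c(OC)c2)CO[C@@H]1c1ccc(O)c(OC)c1 | intermediate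
23 | vinyl stearate (ethenyl octadecanoate) | CCCCCCCCCCCCCCCCCC(=O)OC=C | starting material
24 | [(2S,3R,4R)-2-(4-hydroxy-3-methoxyphenyl)-4-(4-hydroxy-3-methoxybenzyl)oxolan-3-yl]methyl octadecanoate | CCCCCCCCCCCCCCCCCC(=O)OC[C@H]1[C@@H](Cc2ccc(O)c(OC)c2)CO[C@@H]1c1ccc(O)c(OC)c1 | target

## Step count and risk

Total step count: 12. Longest linear sequence: 9 steps (steps 1, 3, 4, 5, 6, 9, 10, 11, 12; the branch through steps 2–6 is equally long). Steps 7 and 8 form a two-step side branch.

**Step 9 (key step).** The most likely failure is C–C bond formation between the enol ether and the still untethered aryl(methoxy)carbenium ion. That attack would occur anti to the C3 arm and lead into the 3,4-trans series. A second failure is acid-mediated addition of methanol across the enol ether. Both arise because the free cation is generated in the presence of the enol ether.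
Fallback: set out from 14 and 16 and build the tether under basic conditions. Acetyl chloride converts 16 into {4-[chloro(methoxy)methyl]-2-methoxyphenoxy}triisopropylsilane F1, which is used at once to alkylate the sodium alkoxide of 14 (NaH, THF, −78 °C). The mixed acetal 18 is then isolated, so the O9–C7' bond exists before any Lewis acid is present. A catalytic amount of TMSOTf with the hindered pyridine ionises 18 alone, where only the tethered cation can form. The sequence returns to the route at 19.

**Step 10.** Ring B may fail to open cleanly: ionisation at C7' may be incomplete so that the reaction stalls at 20, the cation may be diverted by proton loss toward C4, or slow ionisation at C2 may begin if forcing conditions are needed.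
Fallback: set out from 19 and stop the silane reduction at −78 °C, so that 20 is isolated. Fluoride (TBAF, THF, 0 °C) frees the phenol of the C7' arene only, giving (1R,3aR,4S,6aR)-1-(4-hydroxy-3-methoxyphenyl)-4-[3-methoxy-4-(tosyloxy)phenyl]tetrahydro-1H,3H-furo[3,4-c]furan F2. Catalytic hydrogenolysis (H2, Pd/C, EtOAc–MeOH) then cuts the benzylic C–O bond para to the free hydroxyl; this is the known type of benzylic ether hydrogenolysis of phenolic furofurans, and the sulfonylated arene is the less reactive partner. The product is {(2S,3R,4R)-4-(4-hydroxy-3-methoxybenzyl)-2-[3-methoxy-4-(tosyloxy)phenyl]oxolan-3-yl}methanol F3. Hydroxide as in step 11 removes the sulfonate and returns to the route at 22.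

**Step 5.** C3–H of 13 is α to the imide carbonyl and allylic to the new enol ether. Amine-mediated proton loss there could move the double bond into conjugation or expel O1 by β-elimination, with loss of the C2/C3 information.
Fallback: set out from 8 and remove the acidifying carbonyl before the enol ether is made. LiBH4 gives (1S,2R)-2-allyl-1-[3-methoxy-4-(tosyloxy)phenyl]propane-1,3-diol F4. Selective silylation of the primary hydroxyl (TBSCl, imidazole) gives its mono-tert-butyldimethylsilyl ether F5. Ozonolysis with reductive work-up gives the lactol (4R,5S)-4-[(tert-butyldimethylsilyloxy)methyl]-5-[3-methoxy-4-(tosyloxy)phenyl]oxolan-2-ol F6. MsCl/Et3N dehydration gives tert-butyl({(2S,3R)-2-[3-methoxy-4-(tosyloxy)phenyl]-2,3-dihydrofuran-3-yl}methoxy)dimethylsilane F7. TBAF at 0 °C, which spares the aryl sulfonate, returns to the route at 14.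

**Step 12.** Acyl transfer may be slow or incomplete because the primary hydroxyl sits between two ring substituents and the substrate is poorly soluble in media that keep the enzyme active.
Fallback: set out from 22, over-acylate, then trim. Stearoyl chloride with pyridine and DMAP gives the tristearate [(2S,3R,4R)-2-[3-methoxy-4-(octadecanoyloxy)phenyl]-4-[3-methoxy-4-(octadecanoyloxy)benzyl]oxolan-3-yl]methyl octadecanoate F8. Pyrrolidine (CH2Cl2, 0 °C → rt) aminolyses the two activated aryl esters and leaves the alkyl ester, returning to the route at 24.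

## Further compounds

F1 | step 9 | {4-[chloro(methoxy)methyl]-2-methoxyphenoxy}triisopropylsilane | COC(Cl)c1ccc(O[Si](C(C)C)(C(C)C)C(C)C)c(OC)c1
F2 | step 10 | (1R,3aR,4S,6aR)-1-(4-hydroxy-3-methoxyphenyl)-4-[3-methoxy-4-(tosyloxy)phenyl]tetrahydro-1H,3H-furo[3,4-c]furan | O2C[C@H]1[C@@H]([C@@H]2c3ccc(O)c(OC)c3)CO[C@@H]1c4ccc(OS(=O)(=O)c5ccc(C)cc5)c(OC)c4
F3 | step 10 | {(2S,3R,4R)-4-(4-hydroxy-3-methoxybenzyl)-2-[3-methoxy-4-(tosyloxy)phenyl]oxolan-3-yl}methanol | OC[C@H]1[C@@H](Cc2ccc(O)c(OC)c2)CO[C@@H]1c1ccc(OS(=O)(=O)c2ccc(C)cc2)c(OC)c1
F4 | step 5 | (1S,2R)-2-allyl-1-[3-methoxy-4-(tosyloxy)phenyl]propane-1,3-diol | OC[C@H]([C@H](O)c1ccc(OS(=O)(=O)c2ccc(C)cc2)c(OC)c1)CC=C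
F5 | step 5 | (1S,2R)-2-[(tert-butyldimethylsilyloxy)methyl]-1-[3-methoxy-4-(tosyloxy)phenyl]pent-4-en-1-ol | CC(C)(C)[Si](C)(C)OC[C@H]([C@H](O)c1ccc(OS(=O)(=O)c2ccc(C)cc2)c(OC)c1)CC=C
F6 | step 5 | (4R,5S)-4-[(tert-butyldimethylsilyloxy)methyl]-5-[3-methoxy-4-(tosyloxy)phenyl]oxolan-2-ol (anomers) | CC(C)(C)[Si](C)(C)OC[C@H]1CC(O)O[C@@H]1c1ccc(OS(=O)(=O)c2ccc(C)cc2)c(OC)c1
F7 | step 5 | tert-butyl({(2S,3R)-2-[3-methoxy-4-(tosyloxy)phenyl]-2,3-dihydrofuran-3-yl}methoxy)dimethylsilane | CC(C)(C)[Si](C)(C)OC[C@H]1C=CO[C@@H]1c1ccc(OS(=O)(=O)c2ccc(C)cc2)c(OC)c1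
F8 | step 12 | [(2S,3R,4R)-2-[3-methoxy-4-(octadecanoyloxy)phenyl]-4-[3-methoxy-4-(octadecanoyloxy)benzyl]oxolan-3-yl]methyl octadecanoate | CCCCCCCCCCCCCCCCCC(=O)OC[C@H]1[C@@H](Cc2ccc(OC(=O)CCCCCCCCCCCCCCCCC)c(OC)c2)CO[C@@H]1c1ccc(OC(=O)CCCCCCCCCCCCCCCCC)c(OC)c1
A1 | alternative 1 | (R)-5-(trityloxymethyl)furan-2(5H)-one | C(c1ccccc1)(c1ccccc1)(c1ccccc1)OC[C@@H]1OC(=O)C=C1
A2 | alternative 1 | 2-[3-methoxy-4-(triisopropylsilyloxy)phenyl]-1,3-dithiane | COc1cc(C2SCCCS2)ccc1O[Si](C(C)C)(C(C)C)C(C)C
A3 | alternative 1 | [4-(bromomethyl)-2-methoxyphenoxy]triisopropylsilane | COc1cc(CBr)ccc1O[Si](C(C)C)(C(C)C)C(C)C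
A4 | alternative 1 | trans,trans α-benzyl β-dithianyl γ-(trityloxymethyl) lactone | C(c1ccccc1)(c1ccccc1)(c1ccccc1)OC[C@@H]1OC(=O)[C@H](Cc2ccc(O[Si](C(C)C)(C(C)C)C(C)C)c(OC)c2)[C@H]1C1(SCCCS1)c1ccc(O[Si](C(C)C)(C(C)C)C(C)C)c(OC)c1
A5 | alternative 2 | 3-[3-methoxy-4-(triisopropylsilyloxy)benzyl]cyclobutanone | O=C1CC(Cc2ccc(O[Si](C(C)C)(C(C)C)C(C)C)c(OC)c2)C1
A6 | alternative 2 | (R)-4-[3-methoxy-4-(triisopropylsilyloxy)benzyl]dihydrofuran-2(3H)-one | O=C1C[C@@H](Cc2ccc(O[Si](C(C)C)(C(C)C)C(C)C)c(OC)c2)CO1
A7 | alternative 3 | (E)-cinnamyl-type ether of the aryl(oxiranyl)methanol, both arenes as triisopropylsilyl ethers (benzylic centre R, epoxide carbon unassigned) | O(C/C=C/c1ccc(O[Si](C(C)C)(C(C)C)C(C)C)c(OC)c1)[C@@H](C1CO1)c1ccc(O[Si](C(C)C)(C(C)C)C(C)C)c(OC)c1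
A8 | alternative 3 | bis(triisopropylsilyl) ether of (+)-lariciresinol | OC[C@H]1[C@@H](Cc2ccc(O[Si](C(C)C)(C(C)C)C(C)C)c(OC)c2)CO[C@@H]1c1ccc(O[Si](C(C)C)(C(C)C)C(C)C)c(OC)c1
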